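**Retrosynthetic overview**
1. Feature: ring A is a 1,2,3-trioxygenated benzene (C1 OMe, C2 OH, C3 O–ring B, C4–C6 Br) in which only the middle oxygen, on C2, is free. An oxygen bridge that stays on one bridgehead when a 7-oxanorbornadiene opens leaves exactly this pattern, so the C2 oxygen is traced back to the ring oxygen of 3-methoxyfuran.
2. C5–Br and C6–Br ⇒ C–H (electrophilic bromination). C4–Br ⇒ C4–CO2H (ipso bromodecarboxylation para to OMe) ⇒ C4–CO2Me.
3. Ring A ⇒ 3-methoxyfuran (supplies C2, C1, C6, C5 and the C2 oxygen) + methyl 3-(2,4-dibromophenoxy)propiolate (supplies C3, C4). The Diels–Alder reaction forms C2–C3 and C4–C5, then acid cleaves C5–O.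
4. Dienophile ⇒ 2,4-dibromophenol + methyl propiolate (oxa-Michael addition, Br2 addition, two dehydrobrominations). The crowded C3–O–aryl bond therefore exists before ring A does.
5. Ring order: ring B is bought and ring A is the only ring made (step 4). The target has no stereocentre.

Key step: step 4

Assumption: 3-methoxyfuran is bought from a specialty supplier and distilled from K2CO3 before use. The ring A numbering of the overview (C1–C6) is used throughout, and ring B is the 2,4-dibromophenyl ring.

**Step 1**
Reactants: 1 2,4-dibromophenol; 2 methyl propiolate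
Product: 3 methyl (E)-3-(2,4-dibromophenoxy)prop-2-enoate
Conditions: DABCO (10 mol %), CH2Cl2, 0 → 23 °C
Reagents that add atoms: none
Why: The amine-catalysed oxa-Michael addition of an acidic phenol to methyl propiolate is a standard entry to β-aryloxyacrylates and should give the more stable E alkene.

**Step 2**
Reactants: 3 methyl (E)-3-(2,4-dibromophenoxy)prop-2-enoate
Product: 5 methyl (Z)-2-bromo-3-(2,4-dibromophenoxy)prop-2-enoate, via dibromo ester 4 (not isolated)
Conditions: Br2 (1.05 equiv), CH2Cl2, 0 → 23 °C; then Et3N (1.2 equiv), 0 °C
Reagents that add atoms: bromine, BrBr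
Why: Bromine addition to the enol-ether double bond followed by E1cB-type loss of HBr (acidic C–H alpha to the ester, labile bromide on the oxygen-bearing carbon) is the usual bromination–dehydrobromination of β-alkoxyacrylates, should give the Z isomer with the remaining vinyl H anti to Br, and should leave the deactivated ring B unbrominated.

**Step 3**
Reactants: 5 methyl (Z)-2-bromo-3-(2,4-dibromophenoxy)prop-2-enoate
Product: 6 methyl 3-(2,4-dibromophenoxy)prop-2-ynoate
Conditions: LiN(SiMe3)2 (1.05 equiv, slow addition), THF, −78 → −40 °C; pH 7 buffer quench; rapid filtration through deactivated silica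
Reagents that add atoms: none
Why: This is base-induced anti dehydrobromination, the classical passage from α-bromoacrylates to propiolates and from β-bromovinyl ethers to ynol ethers; the vinyl H is acidified by the geminal aryloxy oxygen, lies cis to the lithium-binding ester carbonyl and anti to Br, and the hindered silylamide should neither add to the electrophilic product nor metalate or exchange the aryl bromides at low temperature.

**Step 4**
Reactants: 6 methyl 3-(2,4-dibromophenoxy)prop-2-ynoate; 7 3-methoxyfuran
Product: 9 methyl 2-(2,4-dibromophenoxy)-3-hydroxy-4-methoxybenzoate, via oxanorbornadiene adduct 8 (not isolated)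
Conditions: 7 (2 equiv), toluene, 80 °C, sealed tube; evaporate volatiles; then CF3CO2H (0.2 equiv), 4 Å MS, CH2Cl2, 0 → 23 °C
Reagents that add atoms: none
Why: This is the Diels–Alder reaction of an alkoxyfuran with an acetylenic ester followed by acid-induced opening of the oxygen bridge and aromatisation, the established furan-to-phenol sequence, applied here to an alkynoate whose β-carbon carries an aryloxy group. The furan α-carbon next to C–OMe has the largest HOMO coefficient and the OAr-bearing alkyne carbon (β to the ester) the largest LUMO coefficient, so ring A closes in one concerted but asynchronous suprafacial [4+2] event in which C2–C3 runs ahead of C4–C5, and only regioisomer 8 is expected. The two bridgehead stereocentres of 8 are tied to each other by the bicycle, form as a racemate and disappear on aromatisation, so nothing has to be controlled. After protonation of the bridge oxygen the C5–O bond breaks rather than C2–O, since the C5 cation is a pentadienyl cation with its charge on C1 and C3, the carbons that carry OMe and OAr, whereas a C2 cation would place charge on C6 and on the ester-bearing C4; loss of the C2 proton then leaves the former furan oxygen as the C2 hydroxyl. Water is kept out (molecular sieves, catalytic anhydrous acid) so that the C1=C6 methyl enol ether is not hydrolysed to a ketone before the bridge opens. The electron-poor dibromophenyl ring draws the oxygen lone pair away from the triple bond, which should keep 6 reactive enough towards the very electron-rich diene.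

**Step 5**
Reactants: 9 methyl 2-(2,4-dibromophenoxy)-3-hydroxy-4-methoxybenzoate
Product: 10 2-(2,4-dibromophenoxy)-3-hydroxy-4-methoxybenzoic acid
Conditions: LiOH·H2O (4 equiv), THF/MeOH/H2O, 50 °C; then 1 M HCl
Reagents that add atoms: lithium hydroxide, [Li+].[OH-]
Why: This is saponification of a methyl benzoate with only one large ortho substituent; the diaryl ether, aryl bromides and methyl ether are inert to aqueous hydroxide, and the phenoxide formed shields ring A from nucleophilic aromatic substitution.

**Step 6**
Reactants: 10 2-(2,4-dibromophenoxy)-3-hydroxy-4-methoxybenzoic acid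
Product: 13 3,4,5-tribromo-2-(2,4-dibromophenoxy)-6-methoxyphenol, via monobromo acid 11 (not isolated), via dibromo acid 12 (not isolated)
Conditions: Br2 (4 equiv), NaOAc (5 equiv), AcOH, 23 → 70 °C; aq. Na2S2O3 work-up
Reagents that add atoms: bromine, BrBr
Why: Electrophilic aromatic bromination is expected first at C5 (para to OH) and then at C6 (ortho to OMe, para to OAr), followed by ipso attack at C4 (para to OMe, ortho to OAr) and loss of CO2 from the carboxylate σ-complex, which is the bromodecarboxylation known for 4-methoxy- and 4-hydroxybenzoic acids and is helped here by strain relief around the twisted carboxyl group; any other order of the three events converges on the same product, and the doubly brominated ring B should stay untouched.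

**Compound list**
1 | 2,4-dibromophenol | Oc1ccc(Br)cc1Br | starting material
2 | methyl propiolate | C#CC(=O)OC | starting material
3 | methyl (E)-3-(2,4-dibromophenoxy)prop-2-enoate | COC(=O)/C=C/Oc1ccc(Br)cc1Br | intermediate
4 | methyl 2,3-dibromo-3-(2,4-dibromophenoxy)propanoate (diastereomer mixture, both centres lost in the same step) | COC(=O)C(Br)C(Br)Oc1ccc(Br)cc1Br | intermediate
5 | methyl (Z)-2-bromo-3-(2,4-dibromophenoxy)prop-2-enoate | COC(=O)/C(Br)=C/Oc1ccc(Br)cc1Br | intermediate
6 | methyl 3-(2,4-dibromophenoxy)prop-2-ynoate | COC(=O)C#COc1ccc(Br)cc1Br | intermediate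
7 | 3-methoxyfuran | COc1ccoc1 | starting material
8 | (±)-methyl 3-(2,4-dibromophenoxy)-5-methoxy-7-oxabicyclo[2.2.1]hepta-2,5-diene-2-carboxylate (racemate, 1S,4R enantiomer drawn) | COC(=O)C1=C(Oc2ccc(Br)cc2Br)[C@@H]3O[C@H]1C=C3OC | intermediate
9 | methyl 2-(2,4-dibromophenoxy)-3-hydroxy-4-methoxybenzoate | COC(=O)c1ccc(OC)c(O)c1Oc1ccc(Br)cc1Br | intermediate
10 | 2-(2,4-dibromophenoxy)-3-hydroxy-4-methoxybenzoic acid | OC(=O)c1ccc(OC)c(O)c1Oc1ccc(Br)cc1Br | intermediate
11 | 6-bromo-2-(2,4-dibromophenoxy)-3-hydroxy-4-methoxybenzoic acid | OC(=O)c1c(Br)cc(OC)c(O)c1Oc1ccc(Br)cc1Br | intermediate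
12 | 5,6-dibromo-2-(2,4-dibromophenoxy)-3-hydroxy-4-methoxybenzoic acid | OC(=O)c1c(Br)c(Br)c(OC)c(O)c1Oc1ccc(Br)cc1Br | intermediate
13 | 3,4,5-tribromo-2-(2,4-dibromophenoxy)-6-methoxyphenol | COc1c(O)c(Oc2ccc(Br)cc2Br)c(Br)c(Br)c1Br | target

Total step count: 6. Longest linear sequence: 6 steps (1 → 3 → 5 → 6 → 9 → 10 → 13).

**Steps most likely to fail**

Step 4. The donor oxygen on the alkyne raises its LUMO, so the cycloaddition may be too slow at temperatures the furan tolerates. Alternatively, the first C2–C3 bond may form without ring closure and end, after proton loss, in plain vinylation of the furan. Early hydrolysis of the enol ether is a lesser danger.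

In the fallback ring A is bought rather than built, and the crowded ether bond is made by an Ullmann coupling that sets out from 1.
- Commercial 2-bromo-3-hydroxy-4-methoxybenzaldehyde F1 is protected (MOMCl, i-Pr2NEt, CH2Cl2) as 2-bromo-4-methoxy-3-(methoxymethoxy)benzaldehyde F2.
- The bromide of this ether is activated by the ortho formyl group and is coupled with 1 (CuI, picolinic acid, K3PO4, DMSO, 90 °C) to give 2-(2,4-dibromophenoxy)-4-methoxy-3-(methoxymethoxy)benzaldehyde F3.
- Pinnick oxidation (NaClO2, NaH2PO4, 2-methyl-2-butene, t-BuOH/H2O) gives 2-(2,4-dibromophenoxy)-4-methoxy-3-(methoxymethoxy)benzoic acid F4.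
- 2 M HCl in THF removes the acetal, and the route is rejoined at 10.

Step 3. The ynol-ether ester is a strong acceptor with a leaving group on its β-carbon. Addition of base or bromide to the product, hydration on silica or oligomerisation during isolation may therefore consume it as it forms.

The fallback avoids 6 altogether by bringing in the aryloxy group after the cycloaddition, and it sets out from 2.
- NBS and catalytic AgNO3 in acetone give methyl 3-bromoprop-2-ynoate F5, a well-used furan dienophile with the same polarisation as 6.
- Its Diels–Alder reaction with 7 (toluene, 23–60 °C) should give (±)-methyl 3-bromo-5-methoxy-7-oxabicyclo[2.2.1]hepta-2,5-diene-2-carboxylate F6.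
- Addition–elimination of 1 at the β-bromoenoate carbon (K2CO3, MeCN, 0 → 23 °C) replaces Br by OAr and rejoins the route at 8, which is opened with acid to 9 as in the second stage of step 4.

Step 6. Once C5 and C6 carry bromine, the methoxy group is twisted out of the ring plane and donates poorly, so ipso attack at C4 may stall. Forcing it with more bromine and heat invites oxidative demethylation to a quinone or slow bromination of ring B.

The fallback separates C–C cleavage from C–Br formation and sets out from 10.
- Protodecarboxylation of the ortho-aryloxy benzoic acid (Ag2CO3 10 mol %, AcOH 5 mol %, DMSO, 120 °C) gives 2-(2,4-dibromophenoxy)-6-methoxyphenol F7.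
- Its three free ring A positions are each activated by an oxygen substituent and are brominated by ordinary electrophilic substitution (Br2 3.3 equiv, NaOAc, AcOH, 23 °C), which rejoins the route at 13.

**Further compounds**
F1 | step 4 | 2-bromo-3-hydroxy-4-methoxybenzaldehyde | COc1ccc(C=O)c(Br)c1O
F2 | step 4 | 2-bromo-4-methoxy-3-(methoxymethoxy)benzaldehyde | COCOc1c(OC)ccc(C=O)c1Br
F3 | step 4 | 2-(2,4-dibromophenoxy)-4-methoxy-3-(methoxymethoxy)benzaldehyde | COCOc1c(OC)ccc(C=O)c1Oc1ccc(Br)cc1Br
F4 | step 4 | 2-(2,4-dibromophenoxy)-4-methoxy-3-(methoxymethoxy)benzoic acid | COCOc1c(OC)ccc(C(=O)O)c1Oc1ccc(Br)cc1Br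
F5 | step 3 | methyl 3-bromoprop-2-ynoate | COC(=O)C#CBr
F6 | step 3 | (±)-methyl 3-bromo-5-methoxy-7-oxabicyclo[2.2.1]hepta-2,5-diene-2-carboxylate (racemate, 1S,4R enantiomer drawn) | COC(=O)C1=C(Br)[C@@H]2O[C@H]1C=C2OC
F7 | step 6 | 2-(2,4-dibromophenoxy)-6-methoxyphenol | COc1cccc(Oc2ccc(Br)cc2Br)c1O
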